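Assumption: the carbinol centre written in the SMILES is (S), and the aryl pinacol boronate and 3-bromo-2-hydroxy-5-methylbenzaldehyde are bought as catalogue compounds.

**Retrosynthetic overview**
- Last move: the ring B phenol is released from its allyl ether, the only protecting group; acid, aldehyde and carbinol travel unprotected.
- Diaryl ether C–O bond: carboxylate-assisted copper Ullmann coupling of a ring A 6-bromo-2-methoxybenzoic acid with 3-allyloxy-5-methylsalicylaldehyde (ring B, from the 3-bromosalicylaldehyde by copper allyloxylation).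
- Ring A carboxyl: ortho-lithiation between OMe and Br, then CO2.
- Key C–C bond (aryl to carbinol carbon, sets the S centre): a (+)-sparteine-lithiated isoamyl carbamate, a chiral α-oxy carbanion standing for the carbonyl carbon of isovaleraldehyde with inverted polarity, is joined to the donor aryl carbon of a pinacol boronate by a 1,2-metallate shift; the C–B bond is then oxidised.
- Ring order: no ring is built; both benzene rings are bought, ring A is elaborated first (side chain, then carboxyl) and ring B is attached last.

**Route**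

Step 1
Reactants: 1 3-methylbutan-1-ol
Product: 2 3-methylbutyl N,N-diisopropylcarbamate
Conditions: i-Pr2NCOCl (1.1 equiv), Et3N (1.3 equiv), CH2Cl2, reflux, 24 h
Reagents that add atoms: N,N-diisopropylcarbamoyl chloride, CC(C)N(C(C)C)C(=O)Cl
Why: Plain O-carbamoylation of a primary alcohol (acyl substitution) installs the directing and leaving group needed for Hoppe deprotonation.

Step 2
Reactants: 2 3-methylbutyl N,N-diisopropylcarbamate; 3 2-(4-bromo-2-methoxyphenyl)-4,4,5,5-tetramethyl-1,3,2-dioxaborolane
Product: 7 (S)-1-(4-bromo-2-methoxyphenyl)-3-methylbutan-1-ol, via lithiated carbamate 4 (not isolated), via boronate complex 5 (not isolated), via secondary boronic ester 6 (not isolated)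
Conditions: 2 (1.3 equiv), s-BuLi (1.25 equiv), (+)-sparteine (1.3 equiv), Et2O, −78 °C, 5 h; then 3 (1.0 equiv), −78 °C, 1 h; MgBr2·OEt2 (1.5 equiv), −78 °C → reflux, 16 h; then 2 M NaOH, 30% H2O2, THF, 0 °C → rt
Reagents that add atoms: hydrogen peroxide, OO
Why: Hoppe deprotonation with (+)-sparteine removes the pro-R hydrogen to give the configurationally stable (R)-α-lithio carbamate, which adds to boron with retention; the aryl group then shifts from boron to carbon with inversion and expels the carbamate (Matteson-type 1,2-metallate rearrangement, Aggarwal lithiation–borylation), and stereoretentive C–B oxidation gives the (S)-alcohol, typically near 97:3 er, with the aryl bromide untouched because the carbanion is consumed by boron at −78 °C.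

Step 3
Reactants: 7 (S)-1-(4-bromo-2-methoxyphenyl)-3-methylbutan-1-ol
Product: 9 6-bromo-3-[(1S)-1-hydroxy-3-methylbutyl]-2-methoxybenzoic acid, via dilithio aryl species 8 (not isolated)
Conditions: LiN(i-Pr)2 (3.0 equiv), THF, −78 °C, 1.5 h; CO2 (g), −78 °C → rt; 1 M HCl
Reagents that add atoms: carbon dioxide, O=C=O
Why: Directed ortho-metalation: after O-deprotonation the amide base removes the most acidic ring proton, the one flanked by OMe and Br (as in 3-bromoanisole), without halogen–lithium exchange, and the aryllithium is carboxylated at −78 °C before LiBr loss; the alkoxide-bearing stereocentre is not touched.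

Step 4
Reactants: 10 3-bromo-2-hydroxy-5-methylbenzaldehyde
Product: 11 3-(allyloxy)-2-hydroxy-5-methylbenzaldehyde
Conditions: NaH (3.5 equiv), allyl alcohol (solvent), 0 °C; then 10, CuCl (0.2 equiv), DMF (co-solvent), 100 °C, 12 h; 1 M HCl
Reagents that add atoms: allyl alcohol, C=CCO
Why: Ullmann-type copper-catalysed alkoxylation of an o-bromophenol (the 5-bromovanillin to syringaldehyde reaction) run with allyloxide instead of methoxide; the phenoxide conjugated to the formyl group shields the aldehyde from alkoxide, and excess allyloxide outcompetes self-arylation.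

Step 5
Reactants: 9 6-bromo-3-[(1S)-1-hydroxy-3-methylbutyl]-2-methoxybenzoic acid; 11 3-(allyloxy)-2-hydroxy-5-methylbenzaldehyde (1.5 equiv)
Product: 12 6-[2-(allyloxy)-6-formyl-4-methylphenoxy]-3-[(1S)-1-hydroxy-3-methylbutyl]-2-methoxybenzoic acid
Conditions: CuI (10 mol %), picolinic acid (20 mol %), K3PO4 (3.5 equiv), DMSO, 90 °C, 24 h, argon; 1 M HCl
Reagents that add atoms: none
Why: Ullmann diaryl ether synthesis in which the ortho-carboxylate binds monovalent copper and speeds oxidative addition of the adjacent C–Br bond (Hurtley-type ortho effect), the picolinate ligand allowing the hindered phenoxide to couple; the secondary alcohol, aldehyde and allyl ether are inert, and no stereocentre is involved.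

Step 6
Reactants: 12 6-[2-(allyloxy)-6-formyl-4-methylphenoxy]-3-[(1S)-1-hydroxy-3-methylbutyl]-2-methoxybenzoic acid
Product: 13 Tenellic acid B
Conditions: Pd(PPh3)4 (5 mol %), p-TolSO2Na (1.5 equiv), THF/MeOH, rt, 2 h; 1 M HCl to pH 3
Reagents that add atoms: none
Why: Tsuji–Trost deallylation: zerovalent palladium ionises the aryl allyl ether to a π-allyl complex that the sulfinate captures as a sulfone, under near-neutral conditions that leave the aldehyde, acid and acid-sensitive benzylic (S)-carbinol alone.

**Compound list**

1 | 3-methylbutan-1-ol | CC(C)CCO | starting material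
2 | 3-methylbutyl N,N-diisopropylcarbamate | CC(C)CCOC(=O)N(C(C)C)C(C)C | intermediate
3 | 2-(4-bromo-2-methoxyphenyl)-4,4,5,5-tetramethyl-1,3,2-dioxaborolane | COc1cc(Br)ccc1B1OC(C)(C)C(C)(C)O1 | starting material
4 | (1R)-1-lithio-3-methylbutyl N,N-diisopropylcarbamate (as its (+)-sparteine chelate) | CC(C)C[C@@H]([Li])OC(=O)N(C(C)C)C(C)C | intermediate
5 | lithium (4-bromo-2-methoxyphenyl)[(1R)-1-(N,N-diisopropylcarbamoyloxy)-3-methylbutyl](pinacolato)borate | CC(C)C[C@@H]([B-]1(c2ccc(Br)cc2OC)OC(C)(C)C(C)(C)O1)OC(=O)N(C(C)C)C(C)C.[Li+] | intermediate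
6 | 2-[(1S)-1-(4-bromo-2-methoxyphenyl)-3-methylbutyl]-4,4,5,5-tetramethyl-1,3,2-dioxaborolane | COc1cc(Br)ccc1[C@@H](B1OC(C)(C)C(C)(C)O1)CC(C)C | intermediate
7 | (S)-1-(4-bromo-2-methoxyphenyl)-3-methylbutan-1-ol | COc1cc(Br)ccc1[C@@H](O)CC(C)C | intermediate
8 | lithium (1S)-1-(4-bromo-3-lithio-2-methoxyphenyl)-3-methylbutan-1-olate | COc1c([Li])c(Br)ccc1[C@@H](O[Li])CC(C)C | intermediate
9 | 6-bromo-3-[(1S)-1-hydroxy-3-methylbutyl]-2-methoxybenzoic acid | COc1c([C@@H](O)CC(C)C)ccc(Br)c1C(=O)O | intermediate
10 | 3-bromo-2-hydroxy-5-methylbenzaldehyde | Cc1cc(Br)c(O)c(C=O)c1 | starting material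
11 | 3-(allyloxy)-2-hydroxy-5-methylbenzaldehyde | C=CCOc1cc(C)cc(C=O)c1O | intermediate
12 | 6-[2-(allyloxy)-6-formyl-4-methylphenoxy]-3-[(1S)-1-hydroxy-3-methylbutyl]-2-methoxybenzoic acid | COc1c([C@@H](O)CC(C)C)ccc(Oc2c(OCC=C)cc(C)cc2C=O)c1C(=O)O | intermediate
13 | Tenellic acid B | COc1c([C@@H](O)CC(C)C)ccc(Oc2c(O)cc(C)cc2C=O)c1C(=O)O | target

**Count and risks**

Total steps: 6. Longest linear sequence: 5 (steps 1, 2, 3, 5, 6); step 4 is the one-step ring B branch.

Most likely to fail, in order: step 5, step 2, step 4.

Fallback for step 5 (the phenol is hindered and deactivated by its ortho formyl group, so the copper coupling may stall or give debromination): reverse the polarity of the ether synthesis. The fallback sets out from 9 and returns at 12. Carboxylate-assisted copper hydroxylation of the C–Br bond of 9 (CuSO4 cat., aq. NaOH, 100 °C) gives 6-hydroxy-3-[(1S)-1-hydroxy-3-methylbutyl]-2-methoxybenzoic acid F4. The electrophile is made from commercial 2-fluoro-5-methylphenol: O-allylation (allyl bromide, K2CO3, acetone) gives 2-(allyloxy)-1-fluoro-4-methylbenzene F5, and lithiation next to fluorine (LiN(i-Pr)2, THF, −78 °C) followed by DMF gives 3-(allyloxy)-2-fluoro-5-methylbenzaldehyde F6. SNAr of the phenoxide of F4 on F6 (K2CO3, DMF, 100 °C), with the fluoride activated by the ortho formyl group, gives 12.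

Fallback for step 2 (the ortho-methoxy boronate may form the ate complex slowly or reversibly, or the aryl group may migrate poorly): keep the same chiral α-oxy carbanion but couple it with an aryl halide. The fallback sets out from 2 and returns at 7. Lithiation as in step 2 gives 4, and ZnCl2 (THF, −78 °C → rt) converts it with retention into (1R)-1-(chlorozincio)-3-methylbutyl N,N-diisopropylcarbamate F1. Negishi coupling with commercial 4-bromo-1-iodo-2-methoxybenzene (Pd(OAc)2, t-Bu3P·HBF4, rt; only C–I reacts, retention at carbon) gives (1S)-1-(4-bromo-2-methoxyphenyl)-3-methylbutyl N,N-diisopropylcarbamate F2. This coupling is modelled on the sparteine lithiation, zinc transmetalation and arylation of N-Boc-pyrrolidine and is itself unproven for O-carbamates. LiAlH4 (THF, 0 °C → rt) then cleaves the carbamate to 7; this is acceptable only at this early stage, where no ester, acid or aldehyde is present.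

Fallback for step 4 (allyloxide may reduce the aryl bromide by hydride transfer or react sluggishly): form the allyl C–O bond by phenoxide alkylation instead of aryl C–O coupling. The fallback sets out from 10 and returns at 11. Copper-mediated hydroxylation of 10 (Cu powder, aq. NaOH, reflux; the 5-bromovanillin to 5-hydroxyvanillin reaction) gives 2,3-dihydroxy-5-methylbenzaldehyde F3. Its dianion (NaH 2.1 equiv, DMSO, rt) is alkylated by allyl bromide (1.0 equiv) at the more nucleophilic, non-chelated 3-oxide to give 11.

**Further compounds**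

F1 | step 2 | (1R)-1-(chlorozincio)-3-methylbutyl N,N-diisopropylcarbamate | CC(C)C[C@@H]([Zn]Cl)OC(=O)N(C(C)C)C(C)C
F2 | step 2 | (1S)-1-(4-bromo-2-methoxyphenyl)-3-methylbutyl N,N-diisopropylcarbamate | COc1cc(Br)ccc1[C@@H](OC(=O)N(C(C)C)C(C)C)CC(C)C
F3 | step 4 | 2,3-dihydroxy-5-methylbenzaldehyde | Cc1cc(O)c(O)c(C=O)c1
F4 | step 5 | 6-hydroxy-3-[(1S)-1-hydroxy-3-methylbutyl]-2-methoxybenzoic acid | COc1c([C@@H](O)CC(C)C)ccc(O)c1C(=O)O
F5 | step 5 | 2-(allyloxy)-1-fluoro-4-methylbenzene | C=CCOc1cc(C)ccc1F
F6 | step 5 | 3-(allyloxy)-2-fluoro-5-methylbenzaldehyde | C=CCOc1cc(C)cc(C=O)c1F
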